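The vessel is closed and stirred and holds a racemate of the two substrates over a single-handed catalyst, with 0.300 M of partner against 0.400 M of substrate together.

- elm: left-handed substrate 0.20 M; right-handed substrate 0.20 M; partner 0.30 M; free catalyst 0.54 mM; added ligand 0.61 mM; the very flask that is asked about, followed so far
- flask: left-handed substrate 0.20 M; partner 0.300 M; free catalyst 0.54 mM; added ligand 0.61 mM; right-handed substrate 0.20 M; time 5.0 d

elm run (percent of the left-handed substrate and right-handed substrate together charged)

| time / d | right-handed substrate / % | left-handed substrate / % |
|---|---|---|
| 0.417 | 43.7 | 41.9 |
| 0.833 | 40.5 | 35.1 |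
| 1.25 | 37.8 | 32.4 |
| 1.67 | 36.0 | 28.4 |
| 2.00 | 35.3 | 25.4 |
| 2.50 | 33.1 | 23.8 |

(standard deviation of a reading: 1 percentage point)

- free catalyst is single-handed; left-handed substrate and right-handed substrate are mirror images of each other, charged as a racemate, each of them at the stated concentration
- what was read earlier has a scatter of 1 percentage point, one standard deviation

- whether the excess of right-handed substrate over left-handed substrate among what is left of the two reaches 99% by 5.0 d (yes / no)
- the highest excess of right-handed substrate over left-handed substrate among what is left of the two up to 5.0 d

If both substrates are taken by the same catalyst and partner, each at a rate proportional to its own concentration, dividing one rate by the other removes time, catalyst and partner. What remains is the selectivity factor: the logarithm of the fraction of left-handed substrate remaining over the same logarithm for right-handed substrate. I read it twice, from separate readings, and get 1.55 at 1.25 d and 1.80 at 2.50 d. They part by 0.250, but the right-handed logarithm is 0.280 in the earlier reading against 0.412 in the later, so the same scatter of 1 percentage point weighs more in the earlier one. I reject neither and carry their mean, the selectivity factor 1.68.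

With this factor, the ratio of left-handed to right-handed substrate remaining is the right-handed fraction raised to the factor minus one. An excess of 99% therefore asks for 0.0395% of the right-handed charge to remain. At one partner per substrate that costs 0.400 M of partner, more than the 0.300 M charged, so my answer is no. By this ratio the excess climbs as substrate goes, so I put its top at the end. If the right-handed substrate keeps shrinking by the factor of the last 1.25 d, 50.8% of its charge remains at 5.0 d, which gives me an excess of 22.5%.

The forecast says no and 24%, a little above my figure, and of the excess it says “It rises steadily”.

The flask gives no and 20.1%.

    free catalyst + left-handed substrate ⇌ catalyst intermediate A (K = 6.00 L mol⁻¹, k = 23.0 L mol⁻¹ min⁻¹)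
    free catalyst + right-handed substrate ⇌ catalyst intermediate B (K = 11.2 L mol⁻¹, k = 8.64 L mol⁻¹ min⁻¹)
    partner + catalyst intermediate A → free catalyst + left-handed product (k = 1.58 L mol⁻¹ min⁻¹)
    partner + catalyst intermediate B → free catalyst + right-handed product (k = 0.523 L mol⁻¹ min⁻¹)
    free catalyst → spent catalyst (k = 4.92 × 10⁻⁴ min⁻¹)
    left-handed product ⇌ right-handed product (k = 6.42 × 10⁻⁴ min⁻¹)
    free catalyst + added ligand ⇌ idle complex (K = 640 L mol⁻¹, k = 1.56 L mol⁻¹ min⁻¹)

In the flask the two intermediates kept turning over with partner while spent catalyst grew from 8.59% of the catalyst charged at 0.500 d to 65.3% at 5.00 d. By then 53.9% of the substrates had reacted and 28% of the partner remained. The 55% of right-handed charge remaining in the flask gives, through the factor, 37.1% of left-handed charge, and the flask holds 37%. The same flask read at 12 d has 49% of right-handed charge remaining, which gives 30.2% of left-handed charge, and it holds 30%.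

(The data are calculated with made-up constants; noise was put on by code.)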